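**Plan**

- Retrosynthesis: the depside ester bond C(=O)–O4' is cut first, giving ring A as 2,4-dimethoxy-3,6-dimethylbenzoic acid and ring B as a benzyl 2,4-dihydroxy-3,6-dimethylbenzoate. Ring B is then cut at C2'–C3', C4'–C5' and C1'–C2' into a diazo enone and 1-(triisopropylsiloxy)propyne.
- Enabling feature: ring B is a resorcinol with the C3' methyl between O2' and O4' and the C1' carboxyl next to the free O2'–H. A vinylketene (supplying C1', C2', C5', C6') and a siloxyalkyne (supplying C3', C4') give exactly this array, with O4' silylated and O2' free.
- Forward order: Wittig olefination and diazo transfer give the diazo enone, and ester homologation gives the siloxyalkyne. The benzannulation closes ring B and fluoride frees O4'. The ring A acid (two steps from a commercial benzoate) is attached by mixed-anhydride esterification, and hydrogenolysis unmasks the acid.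
- Stereochemistry: the target has no stereocentre. The only geometric element, the E enoate, is set in the Wittig step and consumed in the annulation.

Key step: step 4

Assumption: methyl 2,4-dihydroxy-3,6-dimethylbenzoate is taken as a purchasable material; primed locants refer to ring B (the hydroxy acid ring), unprimed ones to ring A.

**Route**

Step 1
Reactants: 1 butane-2,3-dione; 2 benzyl (triphenylphosphoranylidene)acetate
Product: 3 benzyl (E)-3-methyl-4-oxopent-2-enoate
Conditions: 1 (3 equiv), CH2Cl2, 0 °C to rt
Reagents that add atoms: none
Why: Wittig olefination with a stabilised ylide, which reacts with one carbonyl of the symmetrical 1,2-dione and should give the E enoate (acetyl trans to the ester), excess volatile dione suppressing double olefination.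

Step 2
Reactants: 3 benzyl (E)-3-methyl-4-oxopent-2-enoate
Product: 5 benzyl (E)-5-diazo-3-methyl-4-oxopent-2-enoate, via trifluoroacetyl diketone 4 (not isolated)
Conditions: LiN(SiMe3)2, THF, −78 °C; CF3CO2CH2CF3, −78 °C; aq HCl work-up; then CH3SO2N3, Et3N, H2O, MeCN, rt
Reagents that add atoms: methanesulfonyl azide, CS(=O)(=O)N=[N+]=[N-]
Why: Detrifluoroacetylative diazo transfer: kinetic enolisation at the acetyl methyl (the only sp3 α-carbon of the ketone) and Claisen acylation by the trifluoroethyl ester give the activated 1,3-diketone 4, to which the sulfonyl azide transfers N2 with loss of the trifluoroacetyl group as its N-mesyl amide, the established entry to α'-diazo enones that cannot be made cleanly by acylating diazomethane.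

Step 3
Reactants: 6 ethyl acetate; 7 triisopropylsilyl trifluoromethanesulfonate
Product: 10 triisopropyl(prop-1-yn-1-yloxy)silane, via dibromoenolate 8 (not isolated), via lithium ynolate 9 (not isolated)
Conditions: CH2Br2, lithium 2,2,6,6-tetramethylpiperidide, THF, −78 °C; 6; LiN(SiMe3)2; n-BuLi, −78 °C to rt; then 7, −78 to 0 °C
Reagents that add atoms: dibromomethane, BrCBr
Why: Kowalski ester homologation: dibromomethyllithium adds to the ester, the derived dibromo enolate 8 undergoes bromine–lithium exchange and a 1,2-shift of methyl to the carbenoid carbon to give ynolate 9, and the bulky silyl triflate then reacts at oxygen, not at carbon, to give the ynol silyl ether.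

Step 4
Reactants: 5 benzyl (E)-5-diazo-3-methyl-4-oxopent-2-enoate; 10 triisopropyl(prop-1-yn-1-yloxy)silane
Product: 15 benzyl 2-hydroxy-3,6-dimethyl-4-(triisopropylsilyloxy)benzoate, via vinylketene 11 (not isolated), via vinylcyclobutenone 12 (not isolated), via dienylketene 13 (not isolated), via cyclohexadienone 14 (not isolated)
Conditions: 10 (1.5 equiv), hν (254 nm, low-pressure Hg lamp), ClCH2CH2Cl, rt; then 80 °C
Reagents that add atoms: none
Why: Irradiation expels N2 from 5 and the enoate-bearing vinyl group migrates (photochemical Wolff rearrangement) to give vinylketene 11, whose ketene C=C undergoes a regioselective (2+2) cycloaddition with ynol ether 10 to give cyclobutenone 12. Reversible 4-electron conrotatory opening of 12 gives dienylketene 13, ring B then closes by a thermally allowed disrotatory 6-electron electrocyclisation that forms C1'–C2', and enolisation of cyclohexadienone 14 delivers phenol 15. The closest known reaction type is the Danheiser benzannulation of α'-diazo enones with trialkylsiloxyalkynes, which gives resorcinol monosilyl ethers of this kind. No stereocentre survives, since the sp3 carbons of 12 and 14 are lost on ring opening and aromatisation. The step needs head-to-tail regiochemistry in the (2+2) event, and the oxygen-polarised alkyne secures it: its nucleophilic methyl-bearing carbon bonds to the electrophilic ketene carbonyl carbon (C2'–C3') and its siloxy carbon to the ketene α-carbon (C4'–C5'), so the methyl lands between the two oxygens and the silyl group on O4'. The E enoate of 5 keeps the ester on the outer side of the triene terminus, which eases the closure and places the ester at C1' beside the new hydroxyl.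

Step 5
Reactants: 15 benzyl 2-hydroxy-3,6-dimethyl-4-(triisopropylsilyloxy)benzoate
Product: 16 benzyl 2,4-dihydroxy-3,6-dimethylbenzoate
Conditions: Bu4NF, AcOH, THF, 0 °C
Reagents that add atoms: none
Why: Fluoride-induced cleavage of an aryl silyl ether, driven by the strong Si–F bond and the good phenoxide leaving group, with acetic acid buffering so that the benzyl ester is left alone.

Step 6
Reactants: 17 methyl 2,4-dihydroxy-3,6-dimethylbenzoate
Product: 18 methyl 2,4-dimethoxy-3,6-dimethylbenzoate
Conditions: CH3I (excess), K2CO3, DMF, 60 °C
Reagents that add atoms: iodomethane, CI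
Why: Williamson ether synthesis on both phenoxides, with excess methyl iodide in warm DMF because the 2-hydroxyl is chelated to the ester and flanked by two substituents.

Step 7
Reactants: 18 methyl 2,4-dimethoxy-3,6-dimethylbenzoate
Product: 19 2,4-dimethoxy-3,6-dimethylbenzoic acid
Conditions: KOH, DMSO–H2O, 90 °C; then aq HCl
Reagents that add atoms: potassium hydroxide, [K+].[OH-]
Why: Saponification of a di-ortho-substituted benzoate, for which hydroxide in hot aqueous DMSO is the standard remedy, the aryl methyl ethers being inert to base.

Step 8
Reactants: 19 2,4-dimethoxy-3,6-dimethylbenzoic acid; 16 benzyl 2,4-dihydroxy-3,6-dimethylbenzoate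
Product: 21 benzyl 4-[(2,4-dimethoxy-3,6-dimethylbenzoyl)oxy]-2-hydroxy-3,6-dimethylbenzoate, via mixed anhydride 20 (not isolated)
Conditions: (CF3CO)2O, toluene, rt
Reagents that add atoms: none
Why: Mixed-anhydride esterification (the trifluoroacetic anhydride method for depsides): the hindered acid is activated as aroyl trifluoroacetate 20, which should acylate the 4-hydroxyl of 16 in preference to the 2-hydroxyl because the latter is hydrogen-bonded to the ester carbonyl and flanked by the ester and the C3' methyl.

Step 9
Reactants: 21 benzyl 4-[(2,4-dimethoxy-3,6-dimethylbenzoyl)oxy]-2-hydroxy-3,6-dimethylbenzoate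
Product: 22 diffractaic acid (4-[(2,4-dimethoxy-3,6-dimethylbenzoyl)oxy]-2-hydroxy-3,6-dimethylbenzoic acid)
Conditions: H2 (1 atm), 10% Pd/C, EtOAc, rt
Reagents that add atoms: none
Why: Catalytic hydrogenolysis of a benzyl ester over palladium on carbon, which leaves the aryl ester link, the methyl ethers and both arenes untouched.

**Compound list**

1 | butane-2,3-dione | CC(=O)C(C)=O | starting material
2 | benzyl (triphenylphosphoranylidene)acetate | O=C(C=P(c1ccccc1)(c1ccccc1)c1ccccc1)OCc1ccccc1 | starting material
3 | benzyl (E)-3-methyl-4-oxopent-2-enoate | CC(=O)/C(C)=C/C(=O)OCc1ccccc1 | intermediate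
4 | benzyl (E)-7,7,7-trifluoro-3-methyl-4,6-dioxohept-2-enoate | O=C(CC(=O)/C(C)=C/C(=O)OCc1ccccc1)C(F)(F)F | intermediate
5 | benzyl (E)-5-diazo-3-methyl-4-oxopent-2-enoate | [N-]=[N+]=CC(=O)/C(C)=C/C(=O)OCc1ccccc1 | intermediate
6 | ethyl acetate | CCOC(C)=O | starting material
7 | triisopropylsilyl trifluoromethanesulfonate | CC(C)[Si](OS(=O)(=O)C(F)(F)F)(C(C)C)C(C)C | starting material
8 | lithium 1,1-dibromoprop-1-en-2-olate | CC(O[Li])=C(Br)Br | intermediate
9 | lithium prop-1-yn-1-olate | CC#CO[Li] | intermediate
10 | triisopropyl(prop-1-yn-1-yloxy)silane | CC#CO[Si](C(C)C)(C(C)C)C(C)C | intermediate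
11 | benzyl (E)-3-methyl-5-oxopenta-2,4-dienoate (vinylketene) | O=C=C/C(C)=C/C(=O)OCc1ccccc1 | intermediate
12 | benzyl (E)-3-[3-methyl-4-oxo-2-(triisopropylsilyloxy)cyclobut-2-en-1-yl]but-2-enoate (racemic at the ring sp3 carbon) | CC1=C(O[Si](C(C)C)(C(C)C)C(C)C)C(/C(C)=C/C(=O)OCc2ccccc2)C1=O | intermediate
13 | benzyl (2E,4E)-3,6-dimethyl-7-oxo-5-(triisopropylsilyloxy)hepta-2,4,6-trienoate (dienylketene) | O=C=C(C)/C(O[Si](C(C)C)(C(C)C)C(C)C)=C\C(C)=C\C(=O)OCc1ccccc1 | intermediate
14 | benzyl 2,5-dimethyl-6-oxo-4-(triisopropylsilyloxy)cyclohexa-2,4-diene-1-carboxylate (racemic) | CC1=CC(O[Si](C(C)C)(C(C)C)C(C)C)=C(C)C(=O)C1C(=O)OCc1ccccc1 | intermediate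
15 | benzyl 2-hydroxy-3,6-dimethyl-4-(triisopropylsilyloxy)benzoate | Cc1cc(O[Si](C(C)C)(C(C)C)C(C)C)c(C)c(O)c1C(=O)OCc1ccccc1 | intermediate
16 | benzyl 2,4-dihydroxy-3,6-dimethylbenzoate | Cc1cc(O)c(C)c(O)c1C(=O)OCc1ccccc1 | intermediate
17 | methyl 2,4-dihydroxy-3,6-dimethylbenzoate | COC(=O)c1c(C)cc(O)c(C)c1O | starting material
18 | methyl 2,4-dimethoxy-3,6-dimethylbenzoate | COC(=O)c1c(C)cc(OC)c(C)c1OC | intermediate
19 | 2,4-dimethoxy-3,6-dimethylbenzoic acid | COc1cc(C)c(C(=O)O)c(OC)c1C | intermediate
20 | 2,4-dimethoxy-3,6-dimethylbenzoic trifluoroacetic anhydride | COc1cc(C)c(C(=O)OC(=O)C(F)(F)F)c(OC)c1C | intermediate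
21 | benzyl 4-[(2,4-dimethoxy-3,6-dimethylbenzoyl)oxy]-2-hydroxy-3,6-dimethylbenzoate | COc1cc(C)c(C(=O)Oc2cc(C)c(C(=O)OCc3ccccc3)c(O)c2C)c(OC)c1C | intermediate
22 | diffractaic acid | COc1cc(C)c(C(=O)Oc2cc(C)c(C(=O)O)c(O)c2C)c(OC)c1C | target

**Step count and risks**

Total step count: 9. Longest linear sequence: 6 steps (steps 1, 2, 4, 5, 8, 9, from butane-2,3-dione).

Steps most likely to fail:

Step 2. The lithium amide, or the cross-conjugated enolate once formed, may add in conjugate fashion to the doubly activated alkene of 3, or deprotonation may occur at the C3 methyl instead of the acetyl methyl, so that trifluoroacetylation is lost to oligomerisation. The fallback sets out from 3 and returns to the route at 5 without any enolate. Acid-mediated α-bromination of the acetyl methyl with phenyltrimethylammonium tribromide in THF should give benzyl (E)-5-bromo-3-methyl-4-oxopent-2-enoate F1, the electron-poor alkene being expected to resist bromine addition. Treatment with N,N'-ditosylhydrazine and DBU in THF at 0 °C should alkylate the hydrazine to benzyl (E)-5-[1,2-bis(4-methylbenzenesulfonyl)hydrazin-1-yl]-3-methyl-4-oxopent-2-enoate F2. This is not isolated and should lose two sulfinate ions under the same base to deliver 5.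

Step 4. Under irradiation the enoate may isomerise from E to Z, after which the Z vinylketene can close through oxygen onto its own ester carbonyl. Ketene dimerisation or hydrolysis of the ynol ether may also outrun the (2+2) capture, and the siloxycyclobutenone may resist ring opening. The fallback gives up the annulation for ring B and secures the same intermediate from the benzoate that also supplies ring A: it sets out from 17 and comes back at 16. Saponification of 17 (KOH, aqueous DMSO, acidification in the cold to avoid decarboxylation) should give 2,4-dihydroxy-3,6-dimethylbenzoic acid F3. Carboxylate-selective alkylation with benzyl bromide and KHCO3 in DMF should then give 16.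

Step 3. Enolisation of ethyl acetate may compete with addition of the carbenoid, and the bromine–lithium exchange and rearrangement may stop short. The acid-sensitive ynol ether may also be lost by hydrolysis during work-up and purification. The fallback keeps triflate 7 as its numbered entry point and replaces the ester by an acetylide. Commercial 1-propynyllithium would be oxidised with lithium tert-butyl peroxide (from t-BuOOH and LiN(SiMe3)2, THF, −78 to 0 °C) to the same ynolate 9. Silylation on oxygen with 7 then rejoins the route at 10, with no new compound on the way.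

**Further compounds**

F1 | step 2 | benzyl (E)-5-bromo-3-methyl-4-oxopent-2-enoate | O=C(CBr)/C(C)=C/C(=O)OCc1ccccc1
F2 | step 2 | benzyl (E)-5-[1,2-bis(4-methylbenzenesulfonyl)hydrazin-1-yl]-3-methyl-4-oxopent-2-enoate | Cc1ccc(cc1)S(=O)(=O)NN(CC(=O)/C(C)=C/C(=O)OCc1ccccc1)S(=O)(=O)c1ccc(C)cc1
F3 | step 4 | 2,4-dihydroxy-3,6-dimethylbenzoic acid | Cc1cc(O)c(C)c(O)c1C(=O)O
F0 | step 3 | none | none
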